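## Retrosynthetic overview

- The target comes from its bis-triethylsilyl ether; the pyran ring is closed last, by 6-endo addition of the C1 hydroxyl to the C3 alkyne carbon of a cyclohexenone-enyne.
- The carbocycle is formed first, in the same flask, by a light-driven titanocene reductive epoxide opening and 6-endo-dig radical cyclization onto a cross-conjugated diynone. This makes the C8a–C4a bond and sets C8a.
- The epoxy diynone comes from acyl substitution of a D-lactate-derived dioxolanone (C6 to C8a, C1) by the lithium ene-diynide of the side chain.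
- Both methyl-carbinol/carbinol pairs come from lactic acid dioxolanone aldols: L-lactate with (S)-2-methylbutanal gives C3'/C4', D-lactate with acrolein gives C7/C8. C5' is bought in (S)-2-methylbutan-1-ol.

Assumption: the registry entry is taken as exactly the stereoisomer of the SMILES, (7S,8S,8aS) in the core and (1'E,3'S,4'R,5'S) in the side chain; core atoms carry isochromene numbers (C1 to C8a) and side-chain atoms are primed, counted from the ring.

## Route

Step 1
Reactants: 1 (S)-lactic acid; 2 pivalaldehyde (2,2-dimethylpropanal)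
Product: 3 (2S,5S)-2-tert-butyl-5-methyl-1,3-dioxolan-4-one
Conditions: p-TsOH·H2O (cat.), H2SO4 (cat.), pentane, reflux, Dean–Stark; recryst. pentane, −78 °C
Reagents that add atoms: none
Why: Acid-catalysed acetalization in which the lactate stereocentre steers the new acetal carbon to the cis isomer under equilibrating conditions, and low-temperature crystallization upgrades it to a single diastereomer.

Step 2
Reactants: 4 (S)-2-methylbutan-1-ol
Product: 5 (S)-2-methylbutanal
Conditions: TEMPO (1 mol%), KBr (10 mol%), NaOCl (1.1 equiv), NaHCO3, CH2Cl2/H2O, 0 °C; used at once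
Reagents that add atoms: none
Why: Buffered oxoammonium (Anelli) oxidation of a primary alcohol stops at the aldehyde and does not epimerize the α-stereocentre when the product is used immediately.

Step 3
Reactants: 3 (2S,5S)-2-tert-butyl-5-methyl-1,3-dioxolan-4-one; 5 (S)-2-methylbutanal
Product: 8 (2S,5R)-2-tert-butyl-5-methyl-5-[(1R,2S)-2-methyl-1-(triethylsilyloxy)butyl]-1,3-dioxolan-4-one, via lithium dioxolanone enolate 6 (not isolated), via lithium aldolate 7 (not isolated)
Conditions: LiN(i-Pr)2 (1.05 equiv), THF, −78 °C; 5 (1.2 equiv), −78 °C; TESOTf (1.5 equiv), 2,6-lutidine, −78 → −40 °C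
Reagents that add atoms: triethylsilyl trifluoromethanesulfonate, CC[Si](CC)(CC)OS(=O)(=O)C(F)(F)F
Why: Aldol addition with self-regeneration of the lactate stereocentre: the planar enolate is attacked anti to the tert-butyl group (net retention, giving 3'S), a closed Zimmerman–Traxler chair with the sec-butyl residue equatorial puts methyl and oxygen syn (giving 4'R), and silyl capture at low temperature prevents retro-aldol.

Step 4
Reactants: 8 (2S,5R)-2-tert-butyl-5-methyl-5-[(1R,2S)-2-methyl-1-(triethylsilyloxy)butyl]-1,3-dioxolan-4-one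
Product: 9 (2S,5R)-2-tert-butyl-5-methyl-5-[(1R,2S)-2-methyl-1-(triethylsilyloxy)butyl]-1,3-dioxolan-4-ol (both C4 anomers)
Conditions: i-Bu2AlH (1.2 equiv), CH2Cl2, −78 °C; aq. potassium sodium tartrate
Reagents that add atoms: none
Why: Partial hydride reduction of a lactone stops at the lactol because the aluminium hemiacetal is stable at −78 °C; the anomeric centre is lost in the next step.

Step 5
Reactants: 9 (2S,5R)-2-tert-butyl-5-methyl-5-[(1R,2S)-2-methyl-1-(triethylsilyloxy)butyl]-1,3-dioxolan-4-ol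
Product: 10 (1E,3S,4R,5S)-1-iodo-3,5-dimethyl-4-(triethylsilyloxy)hept-1-en-3-ol
Conditions: CrCl2 (8 equiv), CHI3 (3 equiv), THF/1,4-dioxane 1:6, 0 → 23 °C
Reagents that add atoms: iodoform, IC(I)I
Why: Takai iodo-olefination with divalent chromium: the lactol opens to the α-hydroxy aldehyde with loss of pivalaldehyde, and the geminal dichromium reagent adds and eliminates to give the E-vinyl iodide, which hindered aldehydes favour strongly.

Step 6
Reactants: 10 (1E,3S,4R,5S)-1-iodo-3,5-dimethyl-4-(triethylsilyloxy)hept-1-en-3-ol; 11 1,4-bis(trimethylsilyl)buta-1,3-diyne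
Product: 14 (5E,7S,8R,9S)-7,9-dimethyl-8-(triethylsilyloxy)-1-(trimethylsilyl)undec-5-ene-1,3-diyn-7-ol, via lithium silyldiynide 12 (not isolated), via terminal silyldiyne 13 (not isolated)
Conditions: 11 (1.5 equiv), MeLi·LiBr (1.5 equiv), Et2O, 0 → 23 °C; aq. NH4Cl; dried Et2O solution added to 10, Pd(PPh3)4 (5 mol%), CuI (10 mol%), i-Pr2NH, THF, 23 °C
Reagents that add atoms: none
Why: Selective mono-desilylation of the bis-silyl diyne followed by Sonogashira coupling, which joins the sp carbon to the vinyl iodide with retention of the E geometry and tolerates the free tertiary alcohol.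

Step 7
Reactants: 15 (R)-lactic acid; 2 pivalaldehyde (2,2-dimethylpropanal)
Product: 16 (2R,5R)-2-tert-butyl-5-methyl-1,3-dioxolan-4-one
Conditions: p-TsOH·H2O (cat.), H2SO4 (cat.), pentane, reflux, Dean–Stark; recryst. pentane, −78 °C
Reagents that add atoms: none
Why: Same acid-catalysed cis-selective acetalization as step 1, in the enantiomeric series.

Step 8
Reactants: 16 (2R,5R)-2-tert-butyl-5-methyl-1,3-dioxolan-4-one; 17 acrolein
Product: 20 (2R,5S)-2-tert-butyl-5-methyl-5-[(1S)-1-(triethylsilyloxy)prop-2-en-1-yl]-1,3-dioxolan-4-one, via lithium enolate 18 (not isolated), via lithium allylic aldolate 19 (not isolated)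
Conditions: LiN(i-Pr)2 (1.05 equiv), THF, −78 °C; 17 (1.3 equiv), −78 °C; TESOTf (1.5 equiv), 2,6-lutidine, −78 → −40 °C
Reagents that add atoms: triethylsilyl trifluoromethanesulfonate, CC[Si](CC)(CC)OS(=O)(=O)C(F)(F)F
Why: The same self-regenerating aldol, as 1,2-addition to the enal: attack anti to tert-butyl gives C7 (S) and the Zimmerman–Traxler chair with vinyl equatorial gives C8 (S), the cis-diol relationship of the target.

Step 9
Reactants: 20 (2R,5S)-2-tert-butyl-5-methyl-5-[(1S)-1-(triethylsilyloxy)prop-2-en-1-yl]-1,3-dioxolan-4-one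
Product: 21 (2R,5S)-2-tert-butyl-5-methyl-5-[(S)-oxiran-2-yl(triethylsilyloxy)methyl]-1,3-dioxolan-4-one (both oxirane epimers)
Conditions: mCPBA (3 equiv), NaHCO3, 1,2-dichloroethane, 45 °C
Reagents that add atoms: 3-chloroperoxybenzoic acid, OOC(=O)c1cccc(Cl)c1
Why: Prilezhaev epoxidation of the terminal alkene under buffered conditions; the new oxirane carbon (future C8a) need not be controlled because both epimers give the same radical in step 11.

Step 10
Reactants: 14 (5E,7S,8R,9S)-7,9-dimethyl-8-(triethylsilyloxy)-1-(trimethylsilyl)undec-5-ene-1,3-diyn-7-ol; 21 (2R,5S)-2-tert-butyl-5-methyl-5-[(S)-oxiran-2-yl(triethylsilyloxy)methyl]-1,3-dioxolan-4-one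
Product: 24 (1S,2S,8E,10S,11R,12S)-2,10-dihydroxy-2,10,12-trimethyl-1-(oxiran-2-yl)-1,11-bis(triethylsilyloxy)tetradec-8-ene-4,6-diyn-3-one, via dilithium enediynide 22 (not isolated), via lithium hemiketal adduct 23 (not isolated)
Conditions: 14 (1.2 equiv), MeLi·LiBr (2.4 equiv), THF, −78 → 23 °C, 2 h; recool to −78 °C, 21 (1.0 equiv), −78 → −50 °C; aq. NH4Cl; SiO2
Reagents that add atoms: none
Why: Acyl substitution of the lactone by a lithium acetylide: the tetrahedral lithium hemiketal resists a second addition and unravels on work-up with loss of pivalaldehyde to the α-hydroxy diynone, while the epoxide is inert without a Lewis acid and no stereocentre is touched.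

Step 11
Reactants: 24 (1S,2S,8E,10S,11R,12S)-2,10-dihydroxy-2,10,12-trimethyl-1-(oxiran-2-yl)-1,11-bis(triethylsilyloxy)tetradec-8-ene-4,6-diyn-3-one
Product: 26 (7S,8S,8aS)-7-hydroxy-3-[(1E,3S,4R,5S)-3-hydroxy-3,5-dimethyl-4-(triethylsilyloxy)hept-1-en-1-yl]-7-methyl-8-(triethylsilyloxy)-1,7,8,8a-tetrahydro-6H-isochromen-6-one, via hydroxy enynone 25 (not isolated)
Conditions: Cp2TiCl2 (10 mol%), Hantzsch ester (1.5 equiv), 2,4,6-collidine·HCl (0.5 equiv), THF (5 mM), green LEDs (525 nm), 23 °C; then DBU (0.2 equiv), 23 °C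
Reagents that add atoms: none
Why: Proposed new method: green-light excitation of Cp2TiCl2 with Hantzsch ester as reductant gives trivalent Cp2TiCl, which opens either epoxide epimer of 24 homolytically to the same secondary β-titanoxy radical at C8a; this nucleophilic radical adds 6-endo-dig to the electron-poor β-alkyne carbon C4a of the diynone (polarity-matched, whereas 5-exo attack at the α-carbon C5 is mismatched) through a chair-like transition state with the CH2O–Ti arm pseudo-equatorial and trans to the C8 silyloxy group, which sets 8aS; the C5 vinyl radical takes hydrogen from the Hantzsch ester, protonolysis returns tetravalent titanium and frees hydroxy enynone 25, and DBU then drives the 6-endo oxa-1,6-addition of the C1 hydroxyl to C3 and lets C8a settle in the same trans arrangement; the closest known reaction type is the titanocene-mediated reductive epoxide opening with 5-exo radical cyclization onto alkynes, including its photoredox-catalytic forms, which has not been shown for 6-endo-dig closure onto an ynone or on epoxy diynones.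

Step 12
Reactants: 26 (7S,8S,8aS)-7-hydroxy-3-[(1E,3S,4R,5S)-3-hydroxy-3,5-dimethyl-4-(triethylsilyloxy)hept-1-en-1-yl]-7-methyl-8-(triethylsilyloxy)-1,7,8,8a-tetrahydro-6H-isochromen-6-one
Product: 27 (7S,8S,8aS)-3-[(1E,3S,4R,5S)-3,4-dihydroxy-3,5-dimethylhept-1-en-1-yl]-7,8-dihydroxy-7-methyl-1,7,8,8a-tetrahydro-6H-isochromen-6-one (CNP0291643.5)
Conditions: Et3N·3HF (6 equiv), MeCN/THF, 23 °C
Reagents that add atoms: none
Why: Fluoride-driven cleavage of the two secondary triethylsilyl ethers under near-neutral conditions, which spare the vinylogous ester, the tertiary allylic alcohol and all stereocentres.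

## Compound list

1 | (S)-lactic acid | C[C@H](O)C(=O)O | starting material
2 | pivalaldehyde (2,2-dimethylpropanal) | CC(C)(C)C=O | starting material
3 | (2S,5S)-2-tert-butyl-5-methyl-1,3-dioxolan-4-one | C[C@@H]1O[C@H](C(C)(C)C)OC1=O | intermediate
4 | (S)-2-methylbutan-1-ol | CC[C@H](C)CO | starting material
5 | (S)-2-methylbutanal | CC[C@H](C)C=O | intermediate
6 | lithium (2S)-2-tert-butyl-5-methyl-1,3-dioxol-4-olate | CC1=C(O[Li])O[C@@H](C(C)(C)C)O1 | intermediate
7 | lithium (1R,2S)-1-[(2S,4R)-2-tert-butyl-4-methyl-5-oxo-1,3-dioxolan-4-yl]-2-methylbutan-1-olate | CC[C@H](C)[C@@H](O[Li])[C@@]1(C)O[C@H](C(C)(C)C)OC1=O | intermediate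
8 | (2S,5R)-2-tert-butyl-5-methyl-5-[(1R,2S)-2-methyl-1-(triethylsilyloxy)butyl]-1,3-dioxolan-4-one | CC[C@H](C)[C@@H](O[Si](CC)(CC)CC)[C@@]1(C)O[C@H](C(C)(C)C)OC1=O | intermediate
9 | (2S,5R)-2-tert-butyl-5-methyl-5-[(1R,2S)-2-methyl-1-(triethylsilyloxy)butyl]-1,3-dioxolan-4-ol (both C4 anomers) | CC[C@H](C)[C@@H](O[Si](CC)(CC)CC)[C@@]1(C)O[C@H](C(C)(C)C)OC1O | intermediate
10 | (1E,3S,4R,5S)-1-iodo-3,5-dimethyl-4-(triethylsilyloxy)hept-1-en-3-ol | CC[C@H](C)[C@@H](O[Si](CC)(CC)CC)[C@@](C)(O)/C=C/I | intermediate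
11 | 1,4-bis(trimethylsilyl)buta-1,3-diyne | C[Si](C)(C)C#CC#C[Si](C)(C)C | starting material
12 | lithium 4-(trimethylsilyl)buta-1,3-diyn-1-ide | [Li]C#CC#C[Si](C)(C)C | intermediate
13 | buta-1,3-diyn-1-yl(trimethyl)silane | C#CC#C[Si](C)(C)C | intermediate
14 | (5E,7S,8R,9S)-7,9-dimethyl-8-(triethylsilyloxy)-1-(trimethylsilyl)undec-5-ene-1,3-diyn-7-ol | CC[C@H](C)[C@@H](O[Si](CC)(CC)CC)[C@@](C)(O)/C=C/C#CC#C[Si](C)(C)C | intermediate
15 | (R)-lactic acid | C[C@@H](O)C(=O)O | starting material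
16 | (2R,5R)-2-tert-butyl-5-methyl-1,3-dioxolan-4-one | C[C@H]1O[C@@H](C(C)(C)C)OC1=O | intermediate
17 | acrolein (prop-2-enal) | C=CC=O | starting material
18 | lithium (2R)-2-tert-butyl-5-methyl-1,3-dioxol-4-olate | CC1=C(O[Li])O[C@H](C(C)(C)C)O1 | intermediate
19 | lithium (1S)-1-[(2R,4S)-2-tert-butyl-4-methyl-5-oxo-1,3-dioxolan-4-yl]prop-2-en-1-olate | C=C[C@H](O[Li])[C@]1(C)O[C@@H](C(C)(C)C)OC1=O | intermediate
20 | (2R,5S)-2-tert-butyl-5-methyl-5-[(1S)-1-(triethylsilyloxy)prop-2-en-1-yl]-1,3-dioxolan-4-one | C=C[C@H](O[Si](CC)(CC)CC)[C@]1(C)O[C@@H](C(C)(C)C)OC1=O | intermediate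
21 | (2R,5S)-2-tert-butyl-5-methyl-5-[(S)-oxiran-2-yl(triethylsilyloxy)methyl]-1,3-dioxolan-4-one (both oxirane epimers) | C1OC1[C@H](O[Si](CC)(CC)CC)[C@]1(C)O[C@@H](C(C)(C)C)OC1=O | intermediate
22 | dilithium (5E,7S,8R,9S)-7,9-dimethyl-7-oxido-8-(triethylsilyloxy)undec-5-ene-1,3-diyn-1-ide | CC[C@H](C)[C@@H](O[Si](CC)(CC)CC)[C@@](C)(O[Li])/C=C/C#CC#C[Li] | intermediate
23 | dilithium salt of the hemiketal from addition of 22 to the lactone carbonyl of 21: (2R,5S)-2-tert-butyl-4-[(5E,7S,8R,9S)-7,9-dimethyl-7-oxido-8-(triethylsilyloxy)undec-5-ene-1,3-diyn-1-yl]-5-methyl-5-[(S)-oxiran-2-yl(triethylsilyloxy)methyl]-1,3-dioxolan-4-olate (C4 and oxirane epimers) | CC[C@H](C)[C@@H](O[Si](CC)(CC)CC)[C@@](C)(O[Li])/C=C/C#CC#CC1(O[Li])O[C@H](C(C)(C)C)O[C@@]1(C)[C@@H](O[Si](CC)(CC)CC)C1CO1 | intermediate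
24 | (1S,2S,8E,10S,11R,12S)-2,10-dihydroxy-2,10,12-trimethyl-1-(oxiran-2-yl)-1,11-bis(triethylsilyloxy)tetradec-8-ene-4,6-diyn-3-one (both oxirane epimers) | CC[C@H](C)[C@@H](O[Si](CC)(CC)CC)[C@@](C)(O)/C=C/C#CC#CC(=O)[C@@](C)(O)[C@@H](O[Si](CC)(CC)CC)C1CO1 | intermediate
25 | (4S,5S,6S)-6-hydroxy-3-[(3E,5S,6R,7S)-5-hydroxy-5,7-dimethyl-6-(triethylsilyloxy)non-3-en-1-yn-1-yl]-4-(hydroxymethyl)-6-methyl-5-(triethylsilyloxy)cyclohex-2-en-1-one | CC[C@H](C)[C@@H](O[Si](CC)(CC)CC)[C@@](C)(O)/C=C/C#CC1=CC(=O)[C@@](C)(O)[C@@H](O[Si](CC)(CC)CC)[C@@H]1CO | intermediate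
26 | (7S,8S,8aS)-7-hydroxy-3-[(1E,3S,4R,5S)-3-hydroxy-3,5-dimethyl-4-(triethylsilyloxy)hept-1-en-1-yl]-7-methyl-8-(triethylsilyloxy)-1,7,8,8a-tetrahydro-6H-isochromen-6-one | CC[C@H](C)[C@@H](O[Si](CC)(CC)CC)[C@@](C)(O)/C=C/C1=CC2=CC(=O)[C@@](C)(O)[C@@H](O[Si](CC)(CC)CC)[C@@H]2CO1 | intermediate
27 | (7S,8S,8aS)-3-[(1E,3S,4R,5S)-3,4-dihydroxy-3,5-dimethylhept-1-en-1-yl]-7,8-dihydroxy-7-methyl-1,7,8,8a-tetrahydro-6H-isochromen-6-one | CC[C@H](C)[C@@H](O)[C@@](C)(O)/C=C/C1=CC2=CC(=O)[C@@](C)(O)[C@@H](O)[C@@H]2CO1 | target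

## Step count and risk

Total steps: 12. Longest linear sequence: 8 steps (1, 3, 4, 5, 6, 10, 11, 12).

The three steps most likely to fail:

Step 11 (the new light-driven radical cyclization). The radical may close 5-exo at C5, be reduced before cyclizing, or the diynone may be reduced by trivalent titanium. The fallback closes both rings by the amine-catalysed Michael addition/oxa-6π-electrocyclization cascade that is already established for this bicyclic core with a simpler dienyl side chain. It sets out from dioxolanone 16 and vinyl iodide 10 and comes back at 26. Compound 16 is taken through the aldol/silylation of step 8 with 2-bromoacrolein in place of acrolein to give (2R,5S)-5-[(1R)-2-bromo-1-(triethylsilyloxy)prop-2-en-1-yl]-2-tert-butyl-5-methyl-1,3-dioxolan-4-one F1. MeLi (1.05 equiv, THF, −78 °C, then aq. NH4Cl) turns the lactone into the methyl ketone (3S,4R)-5-bromo-3-hydroxy-3-methyl-4-(triethylsilyloxy)hex-5-en-2-one F2 with loss of pivalaldehyde. Sonogashira coupling with ethynyltrimethylsilane (Pd(PPh3)4, CuI, i-Pr2NH) gives (3S,4S)-3-hydroxy-3-methyl-5-methylidene-4-(triethylsilyloxy)-7-(trimethylsilyl)hept-6-yn-2-one F3, and K2CO3 in MeOH frees the terminal enyne (3S,4S)-3-hydroxy-3-methyl-5-methylidene-4-(triethylsilyloxy)hept-6-yn-2-one F4. Carbonylative Sonogashira coupling of F4 with 10 (PdCl2(PPh3)2, CuI, Et3N, CO 1 atm, THF) gives the acyclic diketone (3S,4S,9E,11S,12R,13S)-3,11-dihydroxy-3,11,13-trimethyl-5-methylidene-4,12-bis(triethylsilyloxy)pentadec-9-en-6-yne-2,8-dione F5. DABCO (20 mol%, CHCl3, 23 °C) adds to the ynone, the methyl ketone enolate closes the carbocycle by Michael addition and loss of the amine, the resulting 2Z-dienone undergoes oxa-6π electrocyclization, and tautomerization of the 2H-pyran into conjugation gives 26 with C8a set by protonation under equilibrating conditions.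

Step 10 (acetylide addition to the dioxolanone). The diynide may add twice once the acetal unravels, or the hemiketal may not collapse cleanly. The fallback sets out from 21 and comes back at 24. LiN(OMe)Me (from MeNHOMe·HCl and n-BuLi, THF, −78 °C) opens the dioxolanone, with loss of pivalaldehyde, to the Weinreb amide (2S,3S)-2-hydroxy-N-methoxy-N,2-dimethyl-3-(oxiran-2-yl)-3-(triethylsilyloxy)propanamide F6. Addition of 22 (2.5 equiv, THF, −78 → 0 °C) to this chelating amide stops cleanly at the ketone stage and gives 24.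

Step 5 (Takai olefination on a lactol). The lactol may open too slowly, or the hindered α-hydroxy aldehyde may be reduced rather than olefinated. The fallback sets out from 9 and comes back at 10. Ohira–Bestmann homologation (dimethyl (1-diazo-2-oxopropyl)phosphonate, K2CO3, MeOH, 0 → 23 °C) acts on the open form of the lactol, with loss of pivalaldehyde, to give the alkyne (3S,4R,5S)-3,5-dimethyl-4-(triethylsilyloxy)hept-1-yn-3-ol F7. Hydrozirconation with Cp2Zr(H)Cl (2.5 equiv, THF, 23 °C) and iodinolysis with I2 then give 10 as the E isomer.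

## Further compounds

F1 | step 11 | (2R,5S)-5-[(1R)-2-bromo-1-(triethylsilyloxy)prop-2-en-1-yl]-2-tert-butyl-5-methyl-1,3-dioxolan-4-one | C=C(Br)[C@H](O[Si](CC)(CC)CC)[C@]1(C)O[C@@H](C(C)(C)C)OC1=O
F2 | step 11 | (3S,4R)-5-bromo-3-hydroxy-3-methyl-4-(triethylsilyloxy)hex-5-en-2-one | CC(=O)[C@@](C)(O)[C@@H](O[Si](CC)(CC)CC)C(Br)=C
F3 | step 11 | (3S,4S)-3-hydroxy-3-methyl-5-methylidene-4-(triethylsilyloxy)-7-(trimethylsilyl)hept-6-yn-2-one | CC(=O)[C@@](C)(O)[C@@H](O[Si](CC)(CC)CC)C(=C)C#C[Si](C)(C)C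
F4 | step 11 | (3S,4S)-3-hydroxy-3-methyl-5-methylidene-4-(triethylsilyloxy)hept-6-yn-2-one | CC(=O)[C@@](C)(O)[C@@H](O[Si](CC)(CC)CC)C(=C)C#C
F5 | step 11 | (3S,4S,9E,11S,12R,13S)-3,11-dihydroxy-3,11,13-trimethyl-5-methylidene-4,12-bis(triethylsilyloxy)pentadec-9-en-6-yne-2,8-dione | CC[C@H](C)[C@@H](O[Si](CC)(CC)CC)[C@@](C)(O)/C=C/C(=O)C#CC(=C)[C@H](O[Si](CC)(CC)CC)[C@](C)(O)C(C)=O
F6 | step 10 | (2S,3S)-2-hydroxy-N-methoxy-N,2-dimethyl-3-(oxiran-2-yl)-3-(triethylsilyloxy)propanamide (both oxirane epimers) | CON(C)C(=O)[C@@](C)(O)[C@@H](O[Si](CC)(CC)CC)C1CO1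
F7 | step 5 | (3S,4R,5S)-3,5-dimethyl-4-(triethylsilyloxy)hept-1-yn-3-ol | CC[C@H](C)[C@@H](O[Si](CC)(CC)CC)[C@@](C)(O)C#C
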